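**Plan**

1. Retrosynthesis (flavan numbering): the C3 vanillate ester is cut first, then ring C is opened at O1–C8a and C4–C4a in one operation (aryne plus silyloxy aldehyde), and the aldehyde is cut at C2–C3 (glycolate aldol).
2. Forward: an Evans glycolate aldol joins ring B to the C2–C3–C4 chain; ring A enters as 3,5-bis(benzyloxy)benzyne and ring C closes in the same flask; the C4 hydroxyl is then removed, O3 is unmasked and acylated, and five benzyl groups are hydrogenolysed.
3. Enabling feature: on ring A, C8a (bearing O1) and C4a (bearing C4) are adjacent, and C4a is flanked by the C5 oxygen. This is the vicinal O,C pattern that addition of a nucleophile and an electrophile across a 3-alkoxybenzyne delivers.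
4. Stereochemistry: C2 and C3 both come from the boron aldol with (S)-4-benzyloxazolidinone, whose syn (2S,3R) adduct maps onto 2R,3R (2,3-cis) in the flavan. Neither C–O bond is broken afterwards, and the C4 carbinol is transient.
5. Protecting groups: phenols as benzyl ethers; O3 as an allyl ether, which is inert to fluoride, aryne and Lewis acid/silane and comes off without DDQ or strong acid, either of which would attack the electron-rich benzylated flavan; the benzylic oxygen as an Et3Si ether, the fluoride-released nucleophile.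

Key step: step 8

Remark: compounds 1, 6 and 23 are taken as catalogue chemicals; ring positions are given in flavan numbering throughout.

**Route**

Step 1
Reactants: 1 3,5-bis(benzyloxy)phenol
Product: 2 3,5-bis(benzyloxy)-2-bromophenol
Conditions: NBS (1.0 equiv), CH2Cl2, −78 °C
Reagents that add atoms: N-bromosuccinimide, O=C1CCC(=O)N1Br
Why: Electrophilic aromatic bromination of a phloroglucinol-type ring, in which NBS at low temperature in a non-polar solvent should be delivered ortho to the free hydroxyl (the two ortho positions are equivalent) and one equivalent limits polybromination.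

Step 2
Reactants: 2 3,5-bis(benzyloxy)-2-bromophenol
Product: 5 3,5-bis(benzyloxy)-2-(trimethylsilyl)phenyl trifluoromethanesulfonate, via aryl trimethylsilyl ether 3 (not isolated), via lithium silylphenoxide 4 (not isolated)
Conditions: HMDS, THF, 70 °C; then n-BuLi, THF, −100 °C; then Tf2O, −100 → −78 °C
Reagents that add atoms: hexamethyldisilazane, C[Si](C)(C)N[Si](C)(C)C; trifluoromethanesulfonic anhydride, O=S(=O)(OS(=O)(=O)C(F)(F)F)C(F)(F)F
Why: O-Silylation followed by bromine–lithium exchange sets off the 1,3 O→C silyl shift (retro-Brook rearrangement) to phenoxide 4, which is triflated in the same flask, the standard preparation of ortho-silylaryl triflates from ortho-bromophenols.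

Step 3
Reactants: 6 2-(allyloxy)acetic acid; 7 (S)-4-benzyl-1,3-oxazolidin-2-one
Product: 9 (S)-3-[2-(allyloxy)acetyl]-4-benzyl-1,3-oxazolidin-2-one, via mixed pivalic anhydride 8 (not isolated)
Conditions: t-BuCOCl, Et3N, THF, −20 °C; then 7, LiCl, −20 °C → rt
Reagents that add atoms: none
Why: N-Acylation of the oxazolidinone through the mixed pivalic anhydride (Et3N/LiCl variant), in which the hindered pivaloyl carbonyl steers attack to the glycolyl carbonyl.

Step 4
Reactants: 9 (S)-3-[2-(allyloxy)acetyl]-4-benzyl-1,3-oxazolidin-2-one; 10 3,4-bis(benzyloxy)benzaldehyde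
Product: 12 (S)-3-{(2S,3R)-2-(allyloxy)-3-[3,4-bis(benzyloxy)phenyl]-3-hydroxypropanoyl}-4-benzyl-1,3-oxazolidin-2-one, via Z-boron enolate 11 (not isolated)
Conditions: Bu2BOTf, Et3N, CH2Cl2, −78 → 0 °C; then 10, −78 → 0 °C; pH 7 buffer, MeOH, H2O2, 0 °C
Reagents that add atoms: none
Why: Evans syn aldol, in which the Z-dibutylboron enolate 11 reacts through a closed Zimmerman–Traxler chair on the face away from the benzyl group of the (S)-auxiliary (carbonyl dipoles opposed), setting both new centres at once as the syn (2S,3R) adduct that corresponds to 2R,3R (2,3-cis) in the flavan.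

Step 5
Reactants: 12 (S)-3-{(2S,3R)-2-(allyloxy)-3-[3,4-bis(benzyloxy)phenyl]-3-hydroxypropanoyl}-4-benzyl-1,3-oxazolidin-2-one
Product: 13 (2S,3R)-2-(allyloxy)-3-[3,4-bis(benzyloxy)phenyl]-3-hydroxy-N-methoxy-N-methylpropanamide
Conditions: MeONHMe·HCl, AlMe3, THF, −20 → 0 °C; aq. potassium sodium tartrate
Reagents that add atoms: N,O-dimethylhydroxylamine hydrochloride, CNOC.Cl
Why: Weinreb transamidation with the aluminium amide, directed to the exocyclic imide carbonyl by the free β-hydroxyl (as its aluminium alkoxide), which releases the auxiliary without touching either stereocentre.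

Step 6
Reactants: 13 (2S,3R)-2-(allyloxy)-3-[3,4-bis(benzyloxy)phenyl]-3-hydroxy-N-methoxy-N-methylpropanamide
Product: 14 (2S,3R)-2-(allyloxy)-3-[3,4-bis(benzyloxy)phenyl]-N-methoxy-N-methyl-3-(triethylsilyloxy)propanamide
Conditions: Et3SiOTf, 2,6-lutidine, CH2Cl2, −78 → 0 °C
Reagents that add atoms: triethylsilyl trifluoromethanesulfonate, CC[Si](CC)(CC)OS(=O)(=O)C(F)(F)F
Why: Silyl triflate/hindered-base silylation of a secondary benzylic alcohol, giving an Et3Si ether that survives the hydride reduction that follows yet should be cleaved by fluoride at a rate comparable with aryl–SiMe3 activation in step 8.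

Step 7
Reactants: 14 (2S,3R)-2-(allyloxy)-3-[3,4-bis(benzyloxy)phenyl]-N-methoxy-N-methyl-3-(triethylsilyloxy)propanamide
Product: 15 (2S,3R)-2-(allyloxy)-3-[3,4-bis(benzyloxy)phenyl]-3-(triethylsilyloxy)propanal
Conditions: i-Bu2AlH, THF, −78 °C; aq. potassium sodium tartrate
Reagents that add atoms: none
Why: Hydride reduction of a Weinreb amide, which stops at the aldehyde because the chelated adduct collapses only on work-up, while low temperature, a neutral tartrate work-up and immediate use without chromatography should keep the α-alkoxy centre intact.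

Step 8
Reactants: 15 (2S,3R)-2-(allyloxy)-3-[3,4-bis(benzyloxy)phenyl]-3-(triethylsilyloxy)propanal; 5 3,5-bis(benzyloxy)-2-(trimethylsilyl)phenyl trifluoromethanesulfonate
Product: 19 (2R,3R)-3-(allyloxy)-5,7-bis(benzyloxy)-2-[3,4-bis(benzyloxy)phenyl]chroman-4-ol (both C4 epimers), via 3,5-bis(benzyloxy)benzyne 16 (not isolated), via cesium alkoxide 17 (not isolated), via aryl cesium adduct 18 (not isolated)
Conditions: 5 (1.3 equiv), CsF (4 equiv), 18-crown-6, THF, 0 °C → rt; then H2O
Reagents that add atoms: none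
Why: Proposed new method: fluoride attacks both silicon centres, so that 5 collapses to aryne 16 (loss of Me3SiF and triflate) while the Et3Si ether of 15 is cleaved to alkoxide 17 with no proton source present; 17 adds to the aryne carbon remote from the benzyloxy group (O1–C8a), and the aryl anion 18, held ortho to the new ether, attacks the aldehyde carbon (C4–C4a) in a 6-exo-trig closure of ring C. The closest known reaction type is the fluoride-promoted annulation of salicylaldehydes or salicylates with ortho-silylaryl triflates to xanthols and xanthones (O-arylation, then intramolecular carbonyl capture of the aryl anion), here transferred from a phenoxide to a secondary benzylic alkoxide. The selectivity the step needs is regiochemical: in a 3-alkoxybenzyne the inductively withdrawing oxygen distorts the triple bond and stabilises negative charge on the adjacent carbon, so the nucleophile should enter at the distal terminus, which puts O1 on C8a and the carbanion on C4a next to the C5 benzyloxy group. Neither the C2–O nor the C3–O bond is touched, so the syn configuration from the aldol is carried into the 2,3-cis flavan; the new C4 carbinol centre is uncontrolled and needs no control because step 9 deletes it. The Et3Si group is chosen so that alkoxide release keeps pace with aryne formation, which keeps the standing concentration of the retro-aldol- and epimerisation-prone β-alkoxide aldehyde low, and the allyl ether at O3 can neither migrate nor be cleaved by fluoride.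

Step 9
Reactants: 19 (2R,3R)-3-(allyloxy)-5,7-bis(benzyloxy)-2-[3,4-bis(benzyloxy)phenyl]chroman-4-ol (both C4 epimers)
Product: 20 (2R,3R)-3-(allyloxy)-5,7-bis(benzyloxy)-2-[3,4-bis(benzyloxy)phenyl]chroman
Conditions: Et3SiH (10 equiv), BF3·OEt2, CH2Cl2 (dilute), −78 → −40 °C
Reagents that add atoms: none
Why: Ionic hydrogenation of a benzylic alcohol (Kursanov–Parnes type), in which either C4 epimer ionises to the same cation, strongly stabilised by the O1, C5 and C7 oxygens of ring A, and is quenched by hydride from the silane, while cold, dilute conditions and excess silane disfavour arylation of a second molecule and C2 and C3 are not involved.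

Step 10
Reactants: 20 (2R,3R)-3-(allyloxy)-5,7-bis(benzyloxy)-2-[3,4-bis(benzyloxy)phenyl]chroman
Product: 22 (2R,3R)-5,7-bis(benzyloxy)-2-[3,4-bis(benzyloxy)phenyl]chroman-3-ol, via prop-1-enyl ether 21 (not isolated)
Conditions: [Ir(cod)(PMePh2)2]PF6 (cat., H2-activated), THF, rt; then 1 M HCl, acetone–H2O, rt
Reagents that add atoms: none
Why: Allyl ether removal by isomerisation–hydrolysis, in which the cationic iridium hydride moves the double bond into conjugation with oxygen and dilute acid cleaves the enol ether 21, a sequence that is routine beside benzyl ethers and needs neither DDQ nor strong acid, which would attack C4–H or the C2–O1 bond of the benzylated flavan.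

Step 11
Reactants: 22 (2R,3R)-5,7-bis(benzyloxy)-2-[3,4-bis(benzyloxy)phenyl]chroman-3-ol; 23 4-(benzyloxy)-3-methoxybenzoic acid
Product: 24 (2R,3R)-5,7-bis(benzyloxy)-2-[3,4-bis(benzyloxy)phenyl]chroman-3-yl 4-(benzyloxy)-3-methoxybenzoate
Conditions: DCC, DMAP, CH2Cl2, rt
Reagents that add atoms: none
Why: Steglich esterification, in which DMAP transfers the carbodiimide-activated acid to the hindered axial 3-hydroxyl, as is routine for 3-O-acylation of tetra-O-benzyl flavan-3-ols, with no stereocentre epimerisable under these conditions.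

Step 12
Reactants: 24 (2R,3R)-5,7-bis(benzyloxy)-2-[3,4-bis(benzyloxy)phenyl]chroman-3-yl 4-(benzyloxy)-3-methoxybenzoate
Product: 25 (2R,3R)-2-(3,4-dihydroxyphenyl)-5,7-dihydroxychroman-3-yl 4-hydroxy-3-methoxybenzoate
Conditions: H2 (1 atm), Pd(OH)2/C, THF–MeOH, rt
Reagents that add atoms: none
Why: Catalytic hydrogenolysis of the five benzyl aryl ethers under neutral conditions, which should leave the aryl ester and the cyclic benzylic C2–O1 ether intact, as in related deprotections of flavan-3-ol esters.

**Compound list**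

1 | 3,5-bis(benzyloxy)phenol | Oc1cc(OCc2ccccc2)cc(OCc2ccccc2)c1 | starting material
2 | 3,5-bis(benzyloxy)-2-bromophenol | Oc1cc(OCc2ccccc2)cc(OCc2ccccc2)c1Br | intermediate
3 | [3,5-bis(benzyloxy)-2-bromophenoxy]trimethylsilane | C[Si](C)(C)Oc1cc(OCc2ccccc2)cc(OCc2ccccc2)c1Br | intermediate
4 | lithium 3,5-bis(benzyloxy)-2-(trimethylsilyl)phenoxide | [Li+].[O-]c1cc(OCc2ccccc2)cc(OCc2ccccc2)c1[Si](C)(C)C | intermediate
5 | 3,5-bis(benzyloxy)-2-(trimethylsilyl)phenyl trifluoromethanesulfonate | C[Si](C)(C)c1c(OCc2ccccc2)cc(OCc2ccccc2)cc1OS(=O)(=O)C(F)(F)F | intermediate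
6 | 2-(allyloxy)acetic acid | C=CCOCC(=O)O | starting material
7 | (S)-4-benzyl-1,3-oxazolidin-2-one | O=C1N[C@@H](Cc2ccccc2)CO1 | starting material
8 | 2-(allyloxy)acetic pivalic anhydride | C=CCOCC(=O)OC(=O)C(C)(C)C | intermediate
9 | (S)-3-[2-(allyloxy)acetyl]-4-benzyl-1,3-oxazolidin-2-one | C=CCOCC(=O)N1C(=O)OC[C@@H]1Cc1ccccc1 | intermediate
10 | 3,4-bis(benzyloxy)benzaldehyde | O=Cc1ccc(OCc2ccccc2)c(OCc2ccccc2)c1 | starting material
11 | (S)-3-{(Z)-2-(allyloxy)-1-[(dibutylboranyl)oxy]vinyl}-4-benzyl-1,3-oxazolidin-2-one | C=CCO/C=C(\OB(CCCC)CCCC)N1C(=O)OC[C@@H]1Cc1ccccc1 | intermediate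
12 | (S)-3-{(2S,3R)-2-(allyloxy)-3-[3,4-bis(benzyloxy)phenyl]-3-hydroxypropanoyl}-4-benzyl-1,3-oxazolidin-2-one | C=CCO[C@H](C(=O)N1C(=O)OC[C@@H]1Cc1ccccc1)[C@H](O)c1ccc(OCc2ccccc2)c(OCc2ccccc2)c1 | intermediate
13 | (2S,3R)-2-(allyloxy)-3-[3,4-bis(benzyloxy)phenyl]-3-hydroxy-N-methoxy-N-methylpropanamide | C=CCO[C@H](C(=O)N(C)OC)[C@H](O)c1ccc(OCc2ccccc2)c(OCc2ccccc2)c1 | intermediate
14 | (2S,3R)-2-(allyloxy)-3-[3,4-bis(benzyloxy)phenyl]-N-methoxy-N-methyl-3-(triethylsilyloxy)propanamide | C=CCO[C@H](C(=O)N(C)OC)[C@H](O[Si](CC)(CC)CC)c1ccc(OCc2ccccc2)c(OCc2ccccc2)c1 | intermediate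
15 | (2S,3R)-2-(allyloxy)-3-[3,4-bis(benzyloxy)phenyl]-3-(triethylsilyloxy)propanal | C=CCO[C@H](C=O)[C@H](O[Si](CC)(CC)CC)c1ccc(OCc2ccccc2)c(OCc2ccccc2)c1 | intermediate
16 | 3,5-bis(benzyloxy)benzyne | c1ccccc1COC1=CC(OCc2ccccc2)=CC#C1 | intermediate
17 | cesium (1R,2S)-2-(allyloxy)-1-[3,4-bis(benzyloxy)phenyl]-3-oxopropan-1-olate | C=CCO[C@H](C=O)[C@H]([O-])c1ccc(OCc2ccccc2)c(OCc2ccccc2)c1.[Cs+] | intermediate
18 | cesium 2-{(1R,2S)-2-(allyloxy)-1-[3,4-bis(benzyloxy)phenyl]-3-oxopropoxy}-4,6-bis(benzyloxy)benzenide | C=CCO[C@H](C=O)[C@H](Oc1cc(OCc2ccccc2)cc(OCc2ccccc2)[c-]1)c1ccc(OCc2ccccc2)c(OCc2ccccc2)c1.[Cs+] | intermediate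
19 | (2R,3R)-3-(allyloxy)-5,7-bis(benzyloxy)-2-[3,4-bis(benzyloxy)phenyl]chroman-4-ol (both C4 epimers) | C=CCO[C@@H]1C(O)c2c(OCc3ccccc3)cc(OCc3ccccc3)cc2O[C@@H]1c1ccc(OCc2ccccc2)c(OCc2ccccc2)c1 | intermediate
20 | (2R,3R)-3-(allyloxy)-5,7-bis(benzyloxy)-2-[3,4-bis(benzyloxy)phenyl]chroman | C=CCO[C@@H]1Cc2c(OCc3ccccc3)cc(OCc3ccccc3)cc2O[C@@H]1c1ccc(OCc2ccccc2)c(OCc2ccccc2)c1 | intermediate
21 | (2R,3R)-5,7-bis(benzyloxy)-2-[3,4-bis(benzyloxy)phenyl]-3-[(E)-prop-1-enyloxy]chroman | C/C=C/O[C@@H]1Cc2c(OCc3ccccc3)cc(OCc3ccccc3)cc2O[C@@H]1c1ccc(OCc2ccccc2)c(OCc2ccccc2)c1 | intermediate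
22 | (2R,3R)-5,7-bis(benzyloxy)-2-[3,4-bis(benzyloxy)phenyl]chroman-3-ol (5,7,3',4'-tetra-O-benzyl-(−)-epicatechin) | O[C@@H]1Cc2c(OCc3ccccc3)cc(OCc3ccccc3)cc2O[C@@H]1c1ccc(OCc2ccccc2)c(OCc2ccccc2)c1 | intermediate
23 | 4-(benzyloxy)-3-methoxybenzoic acid | COc1cc(C(=O)O)ccc1OCc1ccccc1 | starting material
24 | (2R,3R)-5,7-bis(benzyloxy)-2-[3,4-bis(benzyloxy)phenyl]chroman-3-yl 4-(benzyloxy)-3-methoxybenzoate | COc1cc(C(=O)O[C@@H]2Cc3c(OCc4ccccc4)cc(OCc4ccccc4)cc3O[C@@H]2c2ccc(OCc3ccccc3)c(OCc3ccccc3)c2)ccc1OCc1ccccc1 | intermediate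
25 | (2R,3R)-2-(3,4-dihydroxyphenyl)-5,7-dihydroxychroman-3-yl 4-hydroxy-3-methoxybenzoate ((−)-epicatechin 3-O-vanillate) | COc1cc(C(=O)O[C@@H]2Cc3c(O)cc(O)cc3O[C@@H]2c2ccc(O)c(O)c2)ccc1O | target

**Step count**

Total: 12 steps. Longest linear sequence: 10 steps (steps 3 to 12); the aryne precursor is a two-step branch (steps 1 and 2).

**Steps most likely to fail, with fallbacks**

Step 8. The fluoride-released β-alkoxide of the aldehyde may fragment by retro-aldol cleavage, or epimerise or eliminate at the α-carbon, before the aryne captures it. The aryl anion may also be protonated before ring closure, or the aryne may be consumed by the aldehyde carbonyl. The fallback makes the same two bonds stepwise by polar chemistry that is known for flavan synthesis, setting out from 15 and returning at 19. 1,3,5-Trifluorobenzene would be lithiated with n-BuLi in THF at −78 °C to (2,4,6-trifluorophenyl)lithium F1, which adds to aldehyde 15 (C4–C4a first) to give 2-(allyloxy)-3-[3,4-bis(benzyloxy)phenyl]-3-(triethylsilyloxy)-1-(2,4,6-trifluorophenyl)propan-1-ol F2 as carbinol epimers, with the two existing centres as in 15. Bu4NF buffered with AcOH in THF would remove the silyl group to give 2-(allyloxy)-1-[3,4-bis(benzyloxy)phenyl]-3-(2,4,6-trifluorophenyl)propane-1,3-diol F3, which has no carbonyl group and so cannot undergo retro-aldol cleavage. KH in THF–DMF would then close ring C by intramolecular nucleophilic aromatic substitution of the benzylic alkoxide on an ortho fluorine (O1–C8a, retention at C2; only the six-membered mode is open), giving (2R,3R)-3-(allyloxy)-2-[3,4-bis(benzyloxy)phenyl]-5,7-difluorochroman-4-ol F4. Exchange of the two remaining fluorines for benzyloxy groups with BnOH/NaH in DMF on heating would give 19.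

Step 9. The C4 cation may alkylate ring A of a second molecule (the condensation that builds proanthocyanidins), or lose H3 to give a flav-3-ene enol ether, which would erase the C3 centre. The fallback removes the oxygen by a radical instead of a cation, setting out from 19 and returning at 21. The allyl group of 19 would first be isomerised with the same iridium catalyst, so that the later C4 radical has no 5-exo cyclisation partner, to give (2R,3R)-5,7-bis(benzyloxy)-2-[3,4-bis(benzyloxy)phenyl]-3-[(E)-prop-1-enyloxy]chroman-4-ol F5. NaH, CS2 and MeI in THF would convert this into O-{(2R,3S)-5,7-bis(benzyloxy)-2-[3,4-bis(benzyloxy)phenyl]-3-[(E)-prop-1-enyloxy]chroman-4-yl} S-methyl dithiocarbonate F6. Barton–McCombie reduction (Bu3SnH, AIBN, toluene, 80 °C, or Et3B/air at rt) would give 21, which is hydrolysed as in step 10.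

Step 1. Bromination may occur para to the hydroxyl, between the two benzyloxy groups, or twice, giving material that cannot lead to the required silyl triflate. The fallback places silicon by directed ortho-metalation instead of halogenation, setting out from 1 and returning at 5. Isopropyl isocyanate and Et3N in CH2Cl2 would give 3,5-bis(benzyloxy)phenyl N-isopropylcarbamate F7. With the N–H masked in the flask (t-BuMe2SiOTf, TMEDA), n-BuLi/TMEDA at −78 °C should lithiate between the carbamate and a benzyloxy group, and Me3SiCl would give 3,5-bis(benzyloxy)-2-(trimethylsilyl)phenyl N-isopropylcarbamate F8 after aqueous work-up. Carbamate cleavage with DBU and Et2NH in MeCN, followed by PhNTf2 in the same flask, would give 5.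

**Further compounds**

F1 | step 8 | (2,4,6-trifluorophenyl)lithium | [Li]c1c(F)cc(F)cc1F
F2 | step 8 | 2-(allyloxy)-3-[3,4-bis(benzyloxy)phenyl]-3-(triethylsilyloxy)-1-(2,4,6-trifluorophenyl)propan-1-ol (carbinol epimers; other centres as in 15) | C=CCO[C@H](C(O)c1c(F)cc(F)cc1F)[C@H](O[Si](CC)(CC)CC)c1ccc(OCc2ccccc2)c(OCc2ccccc2)c1
F3 | step 8 | 2-(allyloxy)-1-[3,4-bis(benzyloxy)phenyl]-3-(2,4,6-trifluorophenyl)propane-1,3-diol (C3 epimers; other centres as in 15) | C=CCO[C@H](C(O)c1c(F)cc(F)cc1F)[C@H](O)c1ccc(OCc2ccccc2)c(OCc2ccccc2)c1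
F4 | step 8 | (2R,3R)-3-(allyloxy)-2-[3,4-bis(benzyloxy)phenyl]-5,7-difluorochroman-4-ol (both C4 epimers) | C=CCO[C@@H]1C(O)c2c(F)cc(F)cc2O[C@@H]1c1ccc(OCc2ccccc2)c(OCc2ccccc2)c1
F5 | step 9 | (2R,3R)-5,7-bis(benzyloxy)-2-[3,4-bis(benzyloxy)phenyl]-3-[(E)-prop-1-enyloxy]chroman-4-ol (both C4 epimers) | C/C=C/O[C@@H]1C(O)c2c(OCc3ccccc3)cc(OCc3ccccc3)cc2O[C@@H]1c1ccc(OCc2ccccc2)c(OCc2ccccc2)c1
F6 | step 9 | O-{(2R,3S)-5,7-bis(benzyloxy)-2-[3,4-bis(benzyloxy)phenyl]-3-[(E)-prop-1-enyloxy]chroman-4-yl} S-methyl dithiocarbonate (both C4 epimers) | C/C=C/O[C@@H]1C(OC(=S)SC)c2c(OCc3ccccc3)cc(OCc3ccccc3)cc2O[C@@H]1c1ccc(OCc2ccccc2)c(OCc2ccccc2)c1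
F7 | step 1 | 3,5-bis(benzyloxy)phenyl N-isopropylcarbamate | CC(C)NC(=O)Oc1cc(OCc2ccccc2)cc(OCc2ccccc2)c1
F8 | step 1 | 3,5-bis(benzyloxy)-2-(trimethylsilyl)phenyl N-isopropylcarbamate | CC(C)NC(=O)Oc1cc(OCc2ccccc2)cc(OCc2ccccc2)c1[Si](C)(C)C
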